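The 14-membered carbocycle C1–C14 carries a δ-lactone (C1, C2, C3, O, C16, C15) and an oxirane (O, C11, C12). The plan rests on that oxirane: C12 is fully substituted (C20 methyl, O, C11, C13), and C10 and C13 lie trans.
Lactone, formed last: the C3–O/C16 acyl bond, closed when a C16 acid and the C3 hydroxyl are set free on the finished macrocycle. C7 comes from reduction of the C7 ketone.
Macrocycle, formed second: C7–C8, by Ni/Cr-mediated closure of a C8 iodoalkene onto a C7 aldehyde.
Oxirane, formed first: C12–C13 and O–C11, from a C13 Grignard reagent and (3R)-3-chloro-6-iodohept-6-en-2-one.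
Fragments: the chloroketone comes from hex-5-yn-1-ol (organocatalytic chlorination sets C11). The bromide comes from (R)-carvone (C1 from the pool, C3 by Luche reduction, C15 by ligand-controlled hydroboration, C4 by Felkin–Anh addition).
Key step: step 16

Numbering: the ring count starts at the lactone ring-fusion CH (C1) and runs C2, lactone O–CH (C3), tertiary carbinol C4 (methyl C18), C5, C6, carbinol C7, C8 (methylene C19), C9, C10, oxirane C11 and C12 (methyl C20), C13, C14. C15 (methyl C17) and carbonyl C16 finish the lactone. In this numbering the target is 1R,3R,4S,7S,11S,12S,15S.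
Assumption: (R)-DTBM-SEGPHOS is taken to be the ligand antipode that delivers hydride to the C15 face giving 15S. Both antipodes are commercial, and the sense is to be confirmed on 11 before scale-up.

Step 1
Reactants: 1 hex-5-yn-1-ol
Product: 2 5-iodohex-5-en-1-ol
Conditions: NaI, Me3SiCl, H2O, MeCN, 0 °C to rt
Reagents that add atoms: sodium iodide, [Na+].[I-]
Why: Markovnikov hydroiodination, in which HI released in the flask protonates the terminal alkyne carbon (C19) and iodide is captured at C8 to give the 2-iodoalk-1-ene, any O-silyl ether being lost on work-up.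

Step 2
Reactants: 2 5-iodohex-5-en-1-ol
Product: 3 5-iodohex-5-enal
Conditions: TEMPO (2,2,6,6-tetramethylpiperidin-1-oxyl, cat.), PhI(OAc)2, CH2Cl2, rt
Reagents that add atoms: none
Why: Oxoammonium (TEMPO) oxidation of a primary alcohol stops at the aldehyde when water is absent and does not touch the iodoalkene.

Step 3
Reactants: 3 5-iodohex-5-enal
Product: 4 (2R)-2-chloro-5-iodohex-5-enal
Conditions: (5R)-5-benzyl-2,2,3-trimethylimidazolidin-4-one·CF3CO2H (10 mol %), 2,3,4,5,6,6-hexachlorocyclohexa-2,4-dien-1-one, acetone, −30 °C; cold pentane extraction, used without chromatography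
Reagents that add atoms: 2,3,4,5,6,6-hexachlorocyclohexa-2,4-dien-1-one, O=C1C(Cl)=C(Cl)C(Cl)=C(Cl)C1(Cl)Cl
Why: Enamine-catalysed electrophilic alpha-chlorination, in which the E-enamine turns away from the gem-dimethyl group, the benzyl group of the (5R) catalyst covers one face, and chlorine enters on the open face to set C11 as R (the (5S) catalyst is the one that gives (S)-2-chloroalkanals).

Step 4
Reactants: 4 (2R)-2-chloro-5-iodohex-5-enal
Product: 5 (2S,3R)-3-chloro-6-iodohept-6-en-2-ol (major carbinol epimer; both epimers are carried on)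
Conditions: MeMgBr, Et2O, −78 °C; sat. aq NH4Cl at −78 °C
Reagents that add atoms: methylmagnesium bromide, C[Mg]Br
Why: Grignard 1,2-addition to the activated aldehyde outruns enolisation at −78 °C, so C11 is kept, and the new carbinol centre (mainly anti by the Cornforth model) does not matter because step 5 removes it.

Step 5
Reactants: 5 (2S,3R)-3-chloro-6-iodohept-6-en-2-ol
Product: 6 (3R)-3-chloro-6-iodohept-6-en-2-one
Conditions: Dess–Martin periodinane, CH2Cl2, 0 °C to rt; short neutral silica plug, stored cold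
Reagents that add atoms: none
Why: Dess–Martin oxidation runs under non-basic conditions, so the alcohol becomes the methyl ketone without enolisation of the chlorine-bearing C11 centre.

Step 6
Reactants: 7 3-bromopropan-1-ol
Product: 8 (3-bromopropoxy)triethylsilane
Conditions: Et3SiCl, imidazole, CH2Cl2, 0 °C
Reagents that add atoms: chlorotriethylsilane, CC[Si](Cl)(CC)CC
Why: Imidazole-promoted silylation masks the hydroxyl so that the bromide can be converted to a Grignard reagent, and a primary triethylsilyl ether can later be oxidised directly.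

Step 7
Reactants: 9 (R)-(−)-carvone
Product: 10 (1R,5R)-cis-carveol
Conditions: NaBH4, CeCl3·7H2O, MeOH, −20 °C
Reagents that add atoms: none
Why: Luche reduction gives clean 1,2-reduction, and axial hydride delivery to the half-chair with an equatorial isopropenyl group places the hydroxyl equatorial and cis to it, which sets C3 (R) relative to the pool centre C1.

Step 8
Reactants: 10 (1R,5R)-cis-carveol
Product: 11 (1R,5R)-cis-carveol tert-butyldimethylsilyl ether
Conditions: t-BuMe2SiCl, imidazole, DMF, rt
Reagents that add atoms: tert-butyl(chloro)dimethylsilane, CC(C)(C)[Si](C)(C)Cl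
Why: Silylation places a bulky, weakly Lewis-basic ether on C3, chosen because a benzyl-type ether would chelate magnesium in step 14 and give the C4 epimer.

Step 9
Reactants: 11 (1R,5R)-cis-carveol tert-butyldimethylsilyl ether
Product: 13 (2S)-2-[(1R,5R)-5-(tert-butyldimethylsilyloxy)-4-methylcyclohex-3-en-1-yl]propan-1-ol, via pinacol boronate 12 (not isolated)
Conditions: CuCl (5 mol %), (R)-DTBM-SEGPHOS (5.5 mol %), KOt-Bu (10 mol %), HBpin, toluene, rt; then aq NaOH, 30% H2O2, THF, 0 °C
Reagents that add atoms: pinacolborane, [H]B1OC(C)(C)C(C)(C)O1 (boron stays only in 12); hydrogen peroxide, OO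
Why: Copper hydride-catalysed anti-Markovnikov hydroboration of a 1,1-disubstituted alkene, in which ligated CuH places H on C15 and Cu on C16 while the chiral bisphosphine tells the methyl from the ring substituent and so sets C15 under catalyst control (substrate control is negligible because C2 and C14 are both CH2), sigma-bond metathesis with HBpin gives 12, oxidation proceeds with retention, and the trisubstituted ring alkene stays inert.

Step 10
Reactants: 13 (2S)-2-[(1R,5R)-5-(tert-butyldimethylsilyloxy)-4-methylcyclohex-3-en-1-yl]propan-1-ol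
Product: 14 16-O-(4-methoxybenzyl) ether of 13
Conditions: NaH, 4-MeOC6H4CH2Cl, Bu4NI (cat.), THF–DMF, 0 °C to rt
Reagents that add atoms: 4-methoxybenzyl chloride, COc1ccc(CCl)cc1
Why: Williamson etherification gives C16 the only oxidatively removable group in the molecule, so that C16 alone can be released late in the route.

Step 11
Reactants: 14 16-O-(4-methoxybenzyl) ether of 13
Product: 16 C13 aldehyde C4 methyl ketone (3-OTBS 16-OPMB), via ozonide 15 (not isolated)
Conditions: O3, CH2Cl2, −78 °C (Sudan Red 7B end point); then PPh3, −78 °C to rt; used at once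
Reagents that add atoms: ozone, [O-][O+]=O
Why: Ozonolysis cleaves the only alkene (C4=C13) far faster than it attacks the anisyl ring at −78 °C, opening the carvone ring to the C13 aldehyde and the C4 methyl ketone without touching C1, C3 or C15.

Step 12
Reactants: 16 C13 aldehyde C4 methyl ketone (3-OTBS 16-OPMB)
Product: 17 C13 alcohol C4 methyl ketone
Conditions: NaBH4 (0.5 equiv), CH2Cl2–EtOH 7:3, −78 °C
Reagents that add atoms: none
Why: Chemoselective borohydride reduction, in which the unhindered aldehyde is reduced at −78 °C much faster than the ketone flanked by the silyloxy-bearing C3.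

Step 13
Reactants: 17 C13 alcohol C4 methyl ketone
Product: 18 C13 bromide C4 methyl ketone
Conditions: CBr4, PPh3, CH2Cl2, 0 °C
Reagents that add atoms: tetrabromomethane, BrC(Br)(Br)Br
Why: The Appel reaction converts the primary alcohol to the bromide under neutral conditions that the ketone and the silyl and PMB ethers tolerate.

Step 14
Reactants: 18 C13 bromide C4 methyl ketone; 8 (3-bromopropoxy)triethylsilane
Product: 20 C4 tertiary alcohol (anti 3-OTBS/4-OH; 7-OTES; 16-OPMB; C13 bromide), via silyloxypropyl Grignard reagent 19 (not isolated)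
Conditions: 8, Mg turnings, THF, rt to 40 °C; then 18, THF, −78 to −40 °C; sat. aq NH4Cl
Reagents that add atoms: magnesium, [Mg] (stays only in 19)
Why: Polar Felkin–Anh addition, in which the non-chelating C3–OSi bond stands perpendicular to the carbonyl and the Grignard reagent enters anti to it past the C3 hydrogen to give the anti 3,4-relationship (4S), while the uncatalysed primary bromide is inert to the reagent at low temperature.

Step 15
Reactants: 20 C4 tertiary alcohol
Product: 21 C13 bromide (3-OTBS, 4-OTES, 7-OTES, 16-OPMB; C1, C3, C4 and C15 arranged as in 34)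
Conditions: Et3SiOTf, 2,6-lutidine, CH2Cl2, 0 °C
Reagents that add atoms: triethylsilyl trifluoromethanesulfonate, CC[Si](CC)(CC)OS(=O)(=O)C(F)(F)F
Why: The silyl triflate is reactive enough to cap the hindered tertiary hydroxyl, removing the last acidic proton before magnesium insertion.

Step 16
Reactants: 21 C13 bromide; 6 (3R)-3-chloro-6-iodohept-6-en-2-one
Product: 24 acyclic (11S,12S)-epoxide bearing the C8 iodoalkene, via C13 Grignard reagent 22 (not isolated), via anti chlorohydrin 23 (not isolated)
Conditions: 21, Mg turnings, THF, 40 °C; cannulated into 6 (1.2 equiv), THF–Et2O, −78 °C; MeOH, −78 °C; then K2CO3, MeOH, −78 °C to rt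
Reagents that add atoms: magnesium, [Mg] (stays only in 22)
Why: The alkylmagnesium bromide 22 adds to the C12 carbonyl of 6 through the Cornforth (equally, polar Felkin–Anh) arrangement, in which the C11–Cl dipole opposes C=O and the nucleophile enters on the side of the C11 hydrogen, giving the anti chlorohydrin 23; this is the classical 1,2-addition of organomagnesium reagents to alpha-chloro carbonyl compounds followed by halohydrin closure. After the cold methanol quench, carbonate deprotonates the tertiary C12 hydroxyl, which turns antiperiplanar to chlorine and displaces it in a 3-exo-tet ring closure. C12 (S) is therefore controlled by the resident C11 chlorine centre, and C11 becomes S by clean inversion of the R centre set catalytically in step 3, so that C10 and C13 end up trans on the oxirane. The step needs carbonyl addition to win over enolisation and over iodine–magnesium exchange: the inductively activated ketone reacts at −78 °C, where a primary alkyl Grignard reagent neither deprotonates it at a competitive rate nor attacks the sp2 C–I bond. Quenching before warming keeps the Lewis-acidic magnesium alkoxide from setting off a semipinacol shift, and the silyl and PMB ethers are inert to carbonate in methanol.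

Step 17
Reactants: 24 acyclic (11S,12S)-epoxide bearing the C8 iodoalkene
Product: 26 C7 aldehyde, via alkoxysulfonium chloride 25 (not isolated)
Conditions: (COCl)2, DMSO, CH2Cl2, −78 to −40 °C; then Et3N, −78 to 0 °C
Reagents that add atoms: dimethyl sulfoxide, CS(C)=O (sulfur and methyl groups stay only in 25)
Why: Swern oxidation applied directly to a primary triethylsilyl ether, in which the chlorosulfonium salt exchanges only the unhindered primary Si–O bond, so the tertiary TES, the TBS and PMB ethers and the oxirane remain.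

Step 18
Reactants: 26 C7 aldehyde
Product: 27 macrocyclic C7 allylic alcohol (both C7 epimers)
Conditions: CrCl2 (15 equiv), NiCl2 (0.15 equiv), DMSO–THF 3:1, rt, slow addition to 1 mM
Reagents that add atoms: none
Why: Nozaki–Hiyama–Kishi reaction, in which zerovalent nickel inserts into the C8–I bond, the alkenyl group passes to trivalent chromium and adds chemoselectively to the aldehyde, high dilution favours the 14-membered ring, and the uncontrolled C7 centre is reset in steps 19 and 20.

Step 19
Reactants: 27 macrocyclic C7 allylic alcohol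
Product: 28 macrocyclic C7 ketone conjugated with the C8 methylene
Conditions: Dess–Martin periodinane, pyridine, CH2Cl2, 0 °C
Reagents that add atoms: none
Why: Pyridine-buffered Dess–Martin oxidation merges both C7 epimers into one enone without acid damage to the oxirane.

Step 20
Reactants: 28 macrocyclic C7 ketone
Product: 29 (7S)-allylic alcohol
Conditions: (R)-Me-CBS oxazaborolidine ((R)-1-methyl-3,3-diphenyltetrahydro-1H,3H-pyrrolo[1,2-c][1,3,2]oxazaborole, 0.5 equiv), catecholborane, toluene, −78 °C
Reagents that add atoms: none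
Why: Corey–Bakshi–Shibata reduction, in which the ketone binds to boron with the branched alkenyl carbon C8 as the large group and C6 as the small one, so the (R) catalyst delivers hydride to the face that gives 7S, and catecholborane at −78 °C avoids conjugate reduction and hydroboration.

Step 21
Reactants: 29 (7S)-allylic alcohol
Product: 30 7-O-TBS ether
Conditions: t-BuMe2SiCl, imidazole, DMF, rt
Reagents that add atoms: tert-butyl(chloro)dimethylsilane, CC(C)(C)[Si](C)(C)Cl
Why: Silyl chloride with imidazole protects C7 from the oxidations that follow without exposing the oxirane to a Lewis-acidic silyl triflate.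

Step 22
Reactants: 30 7-O-TBS ether
Product: 31 C16 primary alcohol
Conditions: DDQ, CH2Cl2–pH 7 buffer, 0 °C
Reagents that add atoms: none
Why: Oxidative PMB cleavage by hydride abstraction from the electron-rich benzylic position frees only C16–OH and leaves the silyl ethers, the alkene and the oxirane intact.

Step 23
Reactants: 31 C16 primary alcohol
Product: 32 C16 carboxylic acid
Conditions: TEMPO (cat.), PhI(OAc)2, MeCN–H2O 1:1, rt
Reagents that add atoms: water, O
Why: TEMPO/PhI(OAc)2 oxidation in aqueous medium takes the sole free alcohol through the aldehyde hydrate to the acid, and because O3, O4 and O7 are all silylated there is no glycol to cleave and no second alcohol to oxidise.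

Step 24
Reactants: 32 C16 carboxylic acid
Product: 34 target CNP0262409.2, via trihydroxy acid 33 (not isolated)
Conditions: Bu4NF, AcOH, THF, rt to 40 °C; work-up at pH 5, concentration from toluene at 40 °C
Reagents that add atoms: none
Why: Buffered fluoride removes all three silyl groups, and the δ-hydroxy acid closes spontaneously on O3 (6-exo-trig lactonisation, preferred over the seven-membered alternative through the tertiary O4) to a lactone in which C14, C4 and C17 are all equatorial, so C15 is not at risk.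

Compound list
1 | hex-5-yn-1-ol | C#CCCCCO | starting material
2 | 5-iodohex-5-en-1-ol | C=C(I)CCCCO | intermediate
3 | 5-iodohex-5-enal | C=C(I)CCCC=O | intermediate
4 | (2R)-2-chloro-5-iodohex-5-enal | O=C[C@H](Cl)CCC(I)=C | intermediate
5 | (2S,3R)-3-chloro-6-iodohept-6-en-2-ol (major carbinol epimer) | C[C@H](O)[C@H](Cl)CCC(I)=C | intermediate
6 | (3R)-3-chloro-6-iodohept-6-en-2-one | CC(=O)[C@H](Cl)CCC(I)=C | intermediate
7 | 3-bromopropan-1-ol | OCCCBr | starting material
8 | (3-bromopropoxy)triethylsilane | BrCCCO[Si](CC)(CC)CC | intermediate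
9 | (R)-(−)-carvone | CC1=CC[C@H](CC1=O)C(C)=C | starting material
10 | (1R,5R)-cis-carveol | CC1=CC[C@H](C[C@H]1O)C(C)=C | intermediate
11 | (1R,5R)-cis-carveol TBS ether | CC1=CC[C@H](C[C@H]1O[Si](C)(C)C(C)(C)C)C(C)=C | intermediate
12 | C16 pinacol boronate (not isolated) | CC1=CC[C@H](C[C@H]1O[Si](C)(C)C(C)(C)C)[C@H](C)CB2OC(C)(C)C(C)(C)O2 | intermediate
13 | (2S)-2-[(1R,5R)-5-(tert-butyldimethylsilyloxy)-4-methylcyclohex-3-en-1-yl]propan-1-ol | CC1=CC[C@H](C[C@H]1O[Si](C)(C)C(C)(C)C)[C@H](C)CO | intermediate
14 | 16-O-PMB ether of 13 | CC1=CC[C@H](C[C@H]1O[Si](C)(C)C(C)(C)C)[C@H](C)COCc2ccc(OC)cc2 | intermediate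
15 | C4/C13 ozonide (1,2,4-trioxolane, acetal carbons undefined; not isolated) | CC12OOC(O1)C[C@H](C[C@H]2O[Si](C)(C)C(C)(C)C)[C@H](C)COCc3ccc(OC)cc3 | intermediate
16 | C13 aldehyde, C4 methyl ketone, 3-OTBS, 16-OPMB | O=CC[C@H](C[C@@H](O[Si](C)(C)C(C)(C)C)C(C)=O)[C@H](C)COCc1ccc(OC)cc1 | intermediate
17 | C13 alcohol, C4 methyl ketone | OCC[C@H](C[C@@H](O[Si](C)(C)C(C)(C)C)C(C)=O)[C@H](C)COCc1ccc(OC)cc1 | intermediate
18 | C13 bromide, C4 methyl ketone | BrCC[C@H](C[C@@H](O[Si](C)(C)C(C)(C)C)C(C)=O)[C@H](C)COCc1ccc(OC)cc1 | intermediate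
19 | 3-(triethylsilyloxy)propylmagnesium bromide (not isolated) | Br[Mg]CCCO[Si](CC)(CC)CC | intermediate
20 | C4 tertiary alcohol, 3-OTBS, 7-OTES, 16-OPMB, C13 bromide | BrCC[C@H](C[C@@H](O[Si](C)(C)C(C)(C)C)[C@@](C)(O)CCCO[Si](CC)(CC)CC)[C@H](C)COCc1ccc(OC)cc1 | intermediate
21 | C13 bromide, 3-OTBS, 4-OTES, 7-OTES, 16-OPMB | BrCC[C@H](C[C@@H](O[Si](C)(C)C(C)(C)C)[C@@](C)(O[Si](CC)(CC)CC)CCCO[Si](CC)(CC)CC)[C@H](C)COCc1ccc(OC)cc1 | intermediate
22 | C13 Grignard reagent from 21 (not isolated) | Br[Mg]CC[C@H](C[C@@H](O[Si](C)(C)C(C)(C)C)[C@@](C)(O[Si](CC)(CC)CC)CCCO[Si](CC)(CC)CC)[C@H](C)COCc1ccc(OC)cc1 | intermediate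
23 | (11R,12S) anti chlorohydrin (not isolated) | C=C(I)CC[C@@H](Cl)[C@@](C)(O)CC[C@H](C[C@@H](O[Si](C)(C)C(C)(C)C)[C@@](C)(O[Si](CC)(CC)CC)CCCO[Si](CC)(CC)CC)[C@H](C)COCc1ccc(OC)cc1 | intermediate
24 | acyclic (11S,12S)-epoxide with C8 iodoalkene | C=C(I)CC[C@@H]1O[C@@]1(C)CC[C@H](C[C@@H](O[Si](C)(C)C(C)(C)C)[C@@](C)(O[Si](CC)(CC)CC)CCCO[Si](CC)(CC)CC)[C@H](C)COCc2ccc(OC)cc2 | intermediate
25 | C7 alkoxysulfonium chloride (not isolated) | C=C(I)CC[C@@H]1O[C@@]1(C)CC[C@H](C[C@@H](O[Si](C)(C)C(C)(C)C)[C@@](C)(O[Si](CC)(CC)CC)CCCO[S+](C)C)[C@H](C)COCc2ccc(OC)cc2.[Cl-] | intermediate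
26 | C7 aldehyde | C=C(I)CC[C@@H]1O[C@@]1(C)CC[C@H](C[C@@H](O[Si](C)(C)C(C)(C)C)[C@@](C)(O[Si](CC)(CC)CC)CCC=O)[C@H](C)COCc2ccc(OC)cc2 | intermediate
27 | macrocyclic C7 allylic alcohol (C7 epimers) | C=C1CC[C@@H]2O[C@@]2(C)CC[C@H](C[C@@H](O[Si](C)(C)C(C)(C)C)[C@@](C)(O[Si](CC)(CC)CC)CCC1O)[C@H](C)COCc3ccc(OC)cc3 | intermediate
28 | macrocyclic C7 enone | C=C1CC[C@@H]2O[C@@]2(C)CC[C@H](C[C@@H](O[Si](C)(C)C(C)(C)C)[C@@](C)(O[Si](CC)(CC)CC)CCC1=O)[C@H](C)COCc3ccc(OC)cc3 | intermediate
29 | (7S)-allylic alcohol | C=C1CC[C@@H]2O[C@@]2(C)CC[C@H](C[C@@H](O[Si](C)(C)C(C)(C)C)[C@@](C)(O[Si](CC)(CC)CC)CC[C@@H]1O)[C@H](C)COCc3ccc(OC)cc3 | intermediate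
30 | 7-O-TBS ether | C=C1CC[C@@H]2O[C@@]2(C)CC[C@H](C[C@@H](O[Si](C)(C)C(C)(C)C)[C@@](C)(O[Si](CC)(CC)CC)CC[C@@H]1O[Si](C)(C)C(C)(C)C)[C@H](C)COCc3ccc(OC)cc3 | intermediate
31 | C16 primary alcohol | C=C1CC[C@@H]2O[C@@]2(C)CC[C@H](C[C@@H](O[Si](C)(C)C(C)(C)C)[C@@](C)(O[Si](CC)(CC)CC)CC[C@@H]1O[Si](C)(C)C(C)(C)C)[C@H](C)CO | intermediate
32 | C16 carboxylic acid | C=C1CC[C@@H]2O[C@@]2(C)CC[C@H](C[C@@H](O[Si](C)(C)C(C)(C)C)[C@@](C)(O[Si](CC)(CC)CC)CC[C@@H]1O[Si](C)(C)C(C)(C)C)[C@H](C)C(O)=O | intermediate
33 | 3,4,7-trihydroxy C16 acid (not isolated) | C=C1CC[C@@H]2O[C@@]2(C)CC[C@H](C[C@@H](O)[C@@](C)(O)CC[C@@H]1O)[C@H](C)C(O)=O | intermediate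
34 | CNP0262409.2 | C=C1CC[C@@H]2O[C@@]2(C)CC[C@@H]2C[C@@H](OC(=O)[C@H]2C)[C@@](C)(O)CC[C@@H]1O | target

Total step count: 24. Longest linear sequence: 18 steps, from (R)-carvone (steps 7 to 24).

Steps most likely to fail

Step 16. Magnesium insertion into the hindered, polyoxygenated bromide may be slow and accompanied by Wurtz coupling. Proton transfer from the chloroketone to the organometallic would consume both partners and erode the C11 configuration. The facial bias of a methyl ketone may also be weaker than that of an aldehyde.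

The fallback sets out from 21 and comes back at 27. It builds the oxirane from an E-alkene by reagent-controlled epoxidation.
- 21 is alkylated with LiC≡CH·H2NCH2CH2NH2 in DMSO to give the terminal alkyne F1.
- Zirconium-catalysed methylalumination (Me3Al, Cp2ZrCl2, CH2Cl2) gives the alkenylalane F2 by syn addition, and iodine converts it to the (E)-iodoalkene F3.
- Commercial 3-bromobut-3-en-1-ol is turned (I2, PPh3, imidazole) into 2-bromo-4-iodobut-1-ene F4, and zinc dust with LiCl in THF gives the alkylzinc iodide F5.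
- Negishi coupling of F3 with F5 (PdCl2(dppf), THF) takes place at the more reactive C–I bond and gives the bromo diene F6.
- Shi epoxidation uses the L-fructose-derived ketone (1,2:4,5-di-O-isopropylidene-β-L-erythro-2,3-hexodiulo-2,6-pyranose) and KHSO5 at buffered pH. It oxidises only the electron-rich trisubstituted alkene and gives the (11S,12S)-bromo epoxide F7.
- The protocol of step 17 takes F7 through the alkoxysulfonium chloride F8 to the bromo aldehyde F9, which is closed with CrCl2/NiCl2 as in step 18 to give 27.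

Step 18. Oligomerisation may outrun ring closure. The alkenylchromium species may be protonated before it finds the aldehyde. Trivalent chromium chloride may open the oxirane.

The fallback sets out from 26 and comes back at 28. It replaces the reductive carbonyl addition by an anionic ring-closing acylation.
- Pinnick oxidation (NaClO2, NaH2PO4, 2-methylbut-2-ene) gives the C7 acid F10.
- Coupling with MeNHOMe·HCl (EDC·HCl, Et3N) gives the Weinreb amide F11.
- Slow addition of F11 to t-BuLi (2.1 equiv) in THF at −78 °C under high dilution triggers iodine–lithium exchange faster than attack on the amide.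
- The alkenyllithium F12 then closes onto the amide. The chelated tetrahedral adduct prevents a second addition and releases enone 28 directly on quench.

Step 9. Hydrocupration of the alkene next to the ring may be slow, or the ligand may fail to override the small substrate bias, leaving C15 poorly defined.

The fallback sets out from 11 and comes back at 13. It uses stereorandom hydroboration followed by enzymatic sorting.
- 9-BBN in THF gives the B-alkyl-9-borabicyclononane F13, and NaOH/H2O2 gives the C15-epimeric alcohol F14.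
- Burkholderia cepacia lipase with vinyl acetate in t-BuOMe is expected, by the empirical rule for 2-methyl-branched primary alcohols, to acylate the 15S epimer faster, giving the (15S)-acetate F15.
- F15 is separated from the unreacted 15R alcohol by chromatography and cleaved with K2CO3 in MeOH to give 13.

Further compounds
F1 | step 16 | terminal alkyne (C11≡C12 on C13; groups as in 21) | C#CCC[C@H](C[C@@H](O[Si](C)(C)C(C)(C)C)[C@@](C)(O[Si](CC)(CC)CC)CCCO[Si](CC)(CC)CC)[C@H](C)COCc1ccc(OC)cc1
F2 | step 16 | (E)-alkenyl(dimethyl)alane | C[Al](C)/C=C(\C)CC[C@H](C[C@@H](O[Si](C)(C)C(C)(C)C)[C@@](C)(O[Si](CC)(CC)CC)CCCO[Si](CC)(CC)CC)[C@H](C)COCc1ccc(OC)cc1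
F3 | step 16 | (E)-C11 iodoalkene | I/C=C(\C)CC[C@H](C[C@@H](O[Si](C)(C)C(C)(C)C)[C@@](C)(O[Si](CC)(CC)CC)CCCO[Si](CC)(CC)CC)[C@H](C)COCc1ccc(OC)cc1
F4 | step 16 | 2-bromo-4-iodobut-1-ene | C=C(Br)CCI
F5 | step 16 | (3-bromobut-3-en-1-yl)zinc iodide | C=C(Br)CC[Zn]I
F6 | step 16 | (11E)-diene with C8 bromoalkene | C=C(Br)CC/C=C(\C)CC[C@H](C[C@@H](O[Si](C)(C)C(C)(C)C)[C@@](C)(O[Si](CC)(CC)CC)CCCO[Si](CC)(CC)CC)[C@H](C)COCc1ccc(OC)cc1
F7 | step 16 | (11S,12S)-epoxide, bromo analogue of 24 | C=C(Br)CC[C@@H]1O[C@@]1(C)CC[C@H](C[C@@H](O[Si](C)(C)C(C)(C)C)[C@@](C)(O[Si](CC)(CC)CC)CCCO[Si](CC)(CC)CC)[C@H](C)COCc2ccc(OC)cc2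
F8 | step 16 | alkoxysulfonium chloride, bromo analogue of 25 | C=C(Br)CC[C@@H]1O[C@@]1(C)CC[C@H](C[C@@H](O[Si](C)(C)C(C)(C)C)[C@@](C)(O[Si](CC)(CC)CC)CCCO[S+](C)C)[C@H](C)COCc2ccc(OC)cc2.[Cl-]
F9 | step 16 | C7 aldehyde, bromo analogue of 26 | C=C(Br)CC[C@@H]1O[C@@]1(C)CC[C@H](C[C@@H](O[Si](C)(C)C(C)(C)C)[C@@](C)(O[Si](CC)(CC)CC)CCC=O)[C@H](C)COCc2ccc(OC)cc2
F10 | step 18 | C7 carboxylic acid with C8 iodoalkene | C=C(I)CC[C@@H]1O[C@@]1(C)CC[C@H](C[C@@H](O[Si](C)(C)C(C)(C)C)[C@@](C)(O[Si](CC)(CC)CC)CCC(O)=O)[C@H](C)COCc2ccc(OC)cc2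
F11 | step 18 | C7 N-methoxy-N-methylamide | C=C(I)CC[C@@H]1O[C@@]1(C)CC[C@H](C[C@@H](O[Si](C)(C)C(C)(C)C)[C@@](C)(O[Si](CC)(CC)CC)CCC(=O)N(C)OC)[C@H](C)COCc2ccc(OC)cc2
F12 | step 18 | C8 alkenyllithium | [Li]C(=C)CC[C@@H]1O[C@@]1(C)CC[C@H](C[C@@H](O[Si](C)(C)C(C)(C)C)[C@@](C)(O[Si](CC)(CC)CC)CCC(=O)N(C)OC)[C@H](C)COCc2ccc(OC)cc2
F13 | step 9 | B-alkyl-9-borabicyclononane (C15 epimers) | CC1=CC[C@H](C[C@H]1O[Si](C)(C)C(C)(C)C)C(C)CB2C3CCCC2CCC3
F14 | step 9 | C15-epimeric alcohol | CC1=CC[C@H](C[C@H]1O[Si](C)(C)C(C)(C)C)C(C)CO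
F15 | step 9 | (15S)-acetate of 13 | CC1=CC[C@H](C[C@H]1O[Si](C)(C)C(C)(C)C)[C@H](C)COC(C)=O
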